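**Plan**
1. Numbering used below: ring carbon C1 carries the chain, C2 is =CH, C3 is CH(OH), C4 is =CH, C5 carries OMe, C6 is CH(OAc).
2. Retrosynthesis: after removal of the acetates, cut C1–C6 and C2–C3, a formal [4+2] between the terminal alkyne C1≡C2 of the chain and the trioxygenated diene C6=C5–C4=C3.
3. Enabling feature: the ring is a cyclohexa-1,4-diene whose two sp3 carbons C3 and C6 are para, cis and oxygenated, which is what an alkyne gives with a diene that has an outward oxygen at each end. The C6 oxygen lies 1,4 to the chain oxygen, so one silicon atom can tie alkyne to diene in a temporary seven-membered silyl acetal ring.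
4. Forward: a C12 Grignard reagent opens (R)-epichlorohydrin and acetylide then gives (R)-heptadec-1-yn-4-ol; i-Pr2Si links it to but-2-yne-1,4-diol, whose C4 unit is turned into the diene by oxidation, methanol addition and soft enolisation.
5. The only carbocycle is closed last (step 7); the tether is then cut, the two freed hydroxyls are acetylated and the C3 silyl ether is removed.
6. Stereochemistry: chain carbinol from (R)-epichlorohydrin; cis C3/C6 from suprafacial addition to the (1E,3Z)-diene; absolute sense of C3/C6 from the chiral bisphospholane ligand on rhodium.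

Key step: step 7

Assumption: the sense of induction of the bisphospholane ligand on this tethered diene cannot be derived in advance; the enantiomer that gives 13 is chosen by trial.

Step 1
Reactants: 1 (R)-epichlorohydrin; 2 dodecylmagnesium bromide
Product: 3 (2R)-1-chloropentadecan-2-ol
Conditions: CuI (10 mol%), THF, −40 to 0 °C; aq. NH4Cl
Reagents that add atoms: none
Why: Copper-catalysed Grignard opening of the epoxide at its unsubstituted carbon (SN2) leaves the stereocentre of 1 untouched, so the chain carbinol is taken from the chiral pool.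

Step 2
Reactants: 3 (2R)-1-chloropentadecan-2-ol; 4 lithium acetylide ethylenediamine complex
Product: 6 (4R)-heptadec-1-yn-4-ol, via (R)-2-tridecyloxirane 5 (not isolated)
Conditions: LiC≡CH·H2NCH2CH2NH2 (3 equiv), DMSO, 0 to 25 °C
Reagents that add atoms: none
Why: The first equivalent of acetylide closes the chlorohydrin to the epoxide (intramolecular Williamson reaction, configuration retained) and the second opens it at the terminal carbon (SN2), a standard homopropargylic alcohol synthesis that does not touch the carbinol centre.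

Step 3
Reactants: 6 (4R)-heptadec-1-yn-4-ol; 7 but-2-yne-1,4-diol
Product: 9 4-[({[(4R)-heptadec-1-yn-4-yl]oxy}di(propan-2-yl)silyl)oxy]but-2-yn-1-ol, via chlorosilane 8 (not isolated)
Conditions: i-Pr2SiCl2 (1.5 equiv), imidazole, CH2Cl2, 0 °C; volatiles removed; then 7 (5 equiv), imidazole, DMF, 25 °C
Reagents that add atoms: dichlorodi(propan-2-yl)silane CC(C)[Si](Cl)(Cl)C(C)C
Why: Stepwise silylation to an unsymmetrical silyl acetal should work because the hindered secondary alcohol takes only one chloride of the dichlorosilane and the excess of the symmetrical diol ensures mono-silylation.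

Step 4
Reactants: 9 4-[({[(4R)-heptadec-1-yn-4-yl]oxy}di(propan-2-yl)silyl)oxy]but-2-yn-1-ol
Product: 10 4-[({[(4R)-heptadec-1-yn-4-yl]oxy}di(propan-2-yl)silyl)oxy]but-2-ynal
Conditions: MnO2 (activated, 15 equiv), CH2Cl2, 25 °C
Reagents that add atoms: none
Why: Manganese dioxide oxidation of a primary propargylic alcohol is selective and non-acidic, so the silyl acetal and the terminal alkyne should survive.

Step 5
Reactants: 10 4-[({[(4R)-heptadec-1-yn-4-yl]oxy}di(propan-2-yl)silyl)oxy]but-2-ynal
Product: 11 (2E)-4-[({[(4R)-heptadec-1-yn-4-yl]oxy}di(propan-2-yl)silyl)oxy]-3-methoxybut-2-enal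
Conditions: MeOH (1.5 equiv), DABCO (10 mol%), CH2Cl2, 0 °C
Reagents that add atoms: methanol CO
Why: Amine-catalysed oxa-Michael addition of methanol to the ynal places the methoxy group on the β-carbon (future C5) and should give the thermodynamically preferred E enal, with the formyl group cis to the CH2O unit.

Step 6
Reactants: 11 (2E)-4-[({[(4R)-heptadec-1-yn-4-yl]oxy}di(propan-2-yl)silyl)oxy]-3-methoxybut-2-enal
Product: 12 (1E,3Z)-1-[(tert-butyldimethylsilyl)oxy]-4-[({[(4R)-heptadec-1-yn-4-yl]oxy}di(propan-2-yl)silyl)oxy]-3-methoxybuta-1,3-diene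
Conditions: TBSOTf (1.3 equiv), Et3N (2.5 equiv), Et2O, −78 to 0 °C; filtration through Et3N-deactivated silica
Reagents that add atoms: tert-butyldimethylsilyl trifluoromethanesulfonate CC(C)(C)[Si](C)(C)OS(=O)(=O)C(F)(F)F
Why: Soft enolisation of the vinylogous ester (O-silylation, then γ-deprotonation at the CH2O carbon) should give the silyl dienol ether, the s-trans enal fixing the E geometry at the new C3=C4 bond and 1,3-allylic strain against the cis formyl-derived carbon turning the C6 oxygen outward (Z at C5=C6).

Step 7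
Reactants: 12 (1E,3Z)-1-[(tert-butyldimethylsilyl)oxy]-4-[({[(4R)-heptadec-1-yn-4-yl]oxy}di(propan-2-yl)silyl)oxy]-3-methoxybuta-1,3-diene
Product: 13 (4R,7R,9aS)-7-[(tert-butyldimethylsilyl)oxy]-9-methoxy-2,2-di(propan-2-yl)-4-tridecyl-4,5,7,9a-tetrahydro-1,3,2-benzodioxasilepine (cyclohexa-1,4-diene fused at C1–C6 to the seven-membered silyl acetal ring; C3 is position 7 and C6 is position 9a)
Conditions: [Rh(nbd)(Me-DuPhos)]SbF6 (5 mol%, ligand antipode chosen for (4R,7R,9aS)-13, nbd removed with H2 before use), CH2Cl2 (0.01 M), 25 °C; Et3N-deactivated silica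
Reagents that add atoms: none
Why: Proposed new method: the cationic monovalent rhodium centre binds the alkyne and the s-cis diene of 12, oxidative cyclisation joins C1 to C6 and the resulting allyl rhodacycle closes C2–C3 by reductive elimination, both bonds forming on one diene face; the closest known reaction type is the rhodium- or nickel-catalysed intramolecular [4+2] cycloaddition of ether-tethered dienynes with three- or four-atom tethers, which also runs enantioselectively with bisphospholane ligands, and what is new here is the five-atom silyl acetal tether and the diene oxygenated at both termini. The cyclohexa-1,4-diene closes as a formal [4+2] with the alkyne as the two-carbon partner, and the seven-membered dioxasilepine closes in the same event in the fused mode, through the C1–C6 bond. The cis relation of C3 and C6 follows from suprafacial addition to a diene whose two terminal oxygens both point outward, and the absolute configuration of the pair is set at the C1–C6 bond-forming step by the chiral ligand, the remote chain carbinol in the flexible tether being expected to add only a small bias. The step needs regiocontrol, which the tether enforces by bringing the internal alkyne carbon to C6, and chemoselectivity over alkyne oligomerisation, which high dilution should secure. Because catalysts of this kind join untethered alkynes and dienes at room temperature, the longer tether should lower the rate but not close the pathway, and the neutral, aprotic medium spares the silyl enol ether and the acid-sensitive product. Geometric isomers of 12 with an inward oxygen cannot adopt the reactive s-cis form and should be left behind.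

Step 8
Reactants: 13 (4R,7R,9aS)-7-[(tert-butyldimethylsilyl)oxy]-9-methoxy-2,2-di(propan-2-yl)-4-tridecyl-4,5,7,9a-tetrahydro-1,3,2-benzodioxasilepine
Product: 14 (1S,4R)-4-[(tert-butyldimethylsilyl)oxy]-2-[(2R)-2-hydroxypentadecyl]-6-methoxycyclohexa-2,5-dien-1-ol
Conditions: TBAF (2.2 equiv), AcOH (2.5 equiv), THF, −20 to 0 °C
Reagents that add atoms: none
Why: Fluoride attacks a dialkoxysilane much faster than a trialkylsilyl ether, so buffered desilylation should free the C6 and chain hydroxyls and keep the C3 silyl ether, the buffer avoiding acid- or base-induced aromatisation.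

Step 9
Reactants: 14 (1S,4R)-4-[(tert-butyldimethylsilyl)oxy]-2-[(2R)-2-hydroxypentadecyl]-6-methoxycyclohexa-2,5-dien-1-ol
Product: 15 (1S,4R)-2-[(2R)-2-(acetyloxy)pentadecyl]-4-[(tert-butyldimethylsilyl)oxy]-6-methoxycyclohexa-2,5-dien-1-yl acetate
Conditions: Ac2O (4 equiv), pyridine, DMAP (10 mol%), CH2Cl2, 0 °C
Reagents that add atoms: acetic anhydride CC(=O)OC(C)=O
Why: DMAP-catalysed acylation should esterify both secondary hydroxyls under basic, non-ionising conditions without touching any stereocentre.

Step 10
Reactants: 15 (1S,4R)-2-[(2R)-2-(acetyloxy)pentadecyl]-4-[(tert-butyldimethylsilyl)oxy]-6-methoxycyclohexa-2,5-dien-1-yl acetate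
Product: 16 (1S,4R)-2-[(2R)-2-(acetyloxy)pentadecyl]-4-hydroxy-6-methoxycyclohexa-2,5-dien-1-yl acetate
Conditions: TBAF (1.5 equiv), AcOH (1.5 equiv), THF, 0 to 25 °C
Reagents that add atoms: none
Why: Buffered fluoride desilylation should remove the secondary allylic silyl ether while the acetic acid buffer suppresses acetyl migration and elimination to the arene.

**Compound list**
1 | (R)-epichlorohydrin | ClC[C@H]1CO1 | starting material
2 | dodecylmagnesium bromide | CCCCCCCCCCCC[Mg]Br | starting material
3 | (2R)-1-chloropentadecan-2-ol | ClC[C@H](O)CCCCCCCCCCCCC | intermediate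
4 | lithium acetylide ethylenediamine complex | [Li]C#C.NCCN | starting material
5 | (R)-2-tridecyloxirane | CCCCCCCCCCCCC[C@@H]1CO1 | intermediate
6 | (4R)-heptadec-1-yn-4-ol | CCCCCCCCCCCCC[C@H](CC#C)O | intermediate
7 | but-2-yne-1,4-diol | OCC#CCO | starting material
8 | chloro{[(4R)-heptadec-1-yn-4-yl]oxy}di(propan-2-yl)silane | CCCCCCCCCCCCC[C@H](CC#C)O[Si](Cl)(C(C)C)C(C)C | intermediate
9 | 4-[({[(4R)-heptadec-1-yn-4-yl]oxy}di(propan-2-yl)silyl)oxy]but-2-yn-1-ol | CCCCCCCCCCCCC[C@H](CC#C)O[Si](C(C)C)(C(C)C)OCC#CCO | intermediate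
10 | 4-[({[(4R)-heptadec-1-yn-4-yl]oxy}di(propan-2-yl)silyl)oxy]but-2-ynal | CCCCCCCCCCCCC[C@H](CC#C)O[Si](C(C)C)(C(C)C)OCC#CC=O | intermediate
11 | (2E)-4-[({[(4R)-heptadec-1-yn-4-yl]oxy}di(propan-2-yl)silyl)oxy]-3-methoxybut-2-enal | CCCCCCCCCCCCC[C@H](CC#C)O[Si](C(C)C)(C(C)C)OC/C(OC)=C\C=O | intermediate
12 | (1E,3Z)-1-[(tert-butyldimethylsilyl)oxy]-4-[({[(4R)-heptadec-1-yn-4-yl]oxy}di(propan-2-yl)silyl)oxy]-3-methoxybuta-1,3-diene | CCCCCCCCCCCCC[C@H](CC#C)O[Si](C(C)C)(C(C)C)O/C=C(OC)/C=C/O[Si](C)(C)C(C)(C)C | intermediate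
13 | (4R,7R,9aS)-7-[(tert-butyldimethylsilyl)oxy]-9-methoxy-2,2-di(propan-2-yl)-4-tridecyl-4,5,7,9a-tetrahydro-1,3,2-benzodioxasilepine | CCCCCCCCCCCCC[C@@H]1CC2=C[C@@H](O[Si](C)(C)C(C)(C)C)C=C(OC)[C@H]2O[Si](C(C)C)(C(C)C)O1 | intermediate
14 | (1S,4R)-4-[(tert-butyldimethylsilyl)oxy]-2-[(2R)-2-hydroxypentadecyl]-6-methoxycyclohexa-2,5-dien-1-ol | CCCCCCCCCCCCC[C@H](CC1=C[C@@H](O[Si](C)(C)C(C)(C)C)C=C(OC)[C@H]1O)O | intermediate
15 | (1S,4R)-2-[(2R)-2-(acetyloxy)pentadecyl]-4-[(tert-butyldimethylsilyl)oxy]-6-methoxycyclohexa-2,5-dien-1-yl acetate | CCCCCCCCCCCCC[C@H](CC1=C[C@@H](O[Si](C)(C)C(C)(C)C)C=C(OC)[C@H]1OC(C)=O)OC(C)=O | intermediate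
16 | (1S,4R)-2-[(2R)-2-(acetyloxy)pentadecyl]-4-hydroxy-6-methoxycyclohexa-2,5-dien-1-yl acetate | CCCCCCCCCCCCC[C@H](CC1=C[C@@H](O)C=C(OC)[C@H]1OC(C)=O)OC(C)=O | target

Total step count: 10. Longest linear sequence: 10 steps (1 to 16).

**Steps most likely to fail**

Step 7 (proposed new method). Ring closure across the five-atom tether may be slower than alkyne oligomerisation, and the ligand may fail to override the facial bias of the tether carbinol, so that the wrong diene face reacts. The fallback drops the tether, sets out from 6 and 7 and comes back at 15. Alcohol 6 is acetylated (Ac2O, pyridine, DMAP) to (4R)-heptadec-1-yn-4-yl acetate F1. Diol 7 is mono-acetylated (Ac2O, pyridine, excess 7) to 4-hydroxybut-2-yn-1-yl acetate F2, oxidised (MnO2) to 4-oxobut-2-yn-1-yl acetate F3, treated with MeOH and DABCO to give (2E)-3-methoxy-4-oxobut-2-en-1-yl acetate F4, and enolised (TBSOTf, Et3N) to (1Z,3E)-4-[(tert-butyldimethylsilyl)oxy]-2-methoxybuta-1,3-dien-1-yl acetate F5. F1 and F5 are then joined by the cobalt-catalysed neutral Diels–Alder reaction of terminal alkynes with oxygenated 1,3-dienes (CoBr2(dppe), Zn, ZnI2, CH2Cl2, 25 °C, monovalent cobalt formed in situ; the ligand on cobalt is the known lever for regiochemistry). Without the tether no facial control is expected, so 15 should form together with its ring diastereomer, (1R,4S)-2-[(2R)-2-(acetyloxy)pentadecyl]-4-[(tert-butyldimethylsilyl)oxy]-6-methoxycyclohexa-2,5-dien-1-yl acetate F6, and the two would be separated by chromatography before step 10.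

Step 6. γ-Deprotonation may deliver the enol ether with the C6 oxygen turned inward, and the tris-oxygenated diene may hydrolyse during isolation. The fallback reverses the order in which the two enol oxygens are silylated, so that the labile C6 enol ether and the tether are formed together in the last operation; it sets out from 6 and comes back at 12. Commercial methyl 2-(dimethoxyphosphoryl)-2-methoxyacetate and (tert-butyldimethylsilyloxy)acetaldehyde are joined by a Horner–Wadsworth–Emmons reaction (NaH, THF) to methyl (2Z)-4-[(tert-butyldimethylsilyl)oxy]-2-methoxybut-2-enoate F7. This is reduced (i-Bu2AlH, CH2Cl2, −78 °C) to (2Z)-4-[(tert-butyldimethylsilyl)oxy]-2-methoxybut-2-en-1-ol F8 and oxidised (MnO2) to (2Z)-4-[(tert-butyldimethylsilyl)oxy]-2-methoxybut-2-enal F9. Alcohol 6 is converted with i-Pr2Si(OTf)2 and 2,6-lutidine (CH2Cl2, −78 °C) into {[(4R)-heptadec-1-yn-4-yl]oxy}di(propan-2-yl)silyl trifluoromethanesulfonate F10, which is used at once with Et3N for soft enolisation of F9 at its γ-CH2 group to give 12.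

Step 8. The C3 silyl ether may be lost together with the tether, or fluoride may induce elimination toward the arene. The fallback avoids fluoride and the free diol; it sets out from 13 and comes back at 15. Methyllithium (2.5 equiv, THF, −78 to 0 °C) displaces both alkoxides from silicon (nucleophilic substitution at a dialkoxysilane, to which the trialkylsilyl ether is inert) and should give dilithium (1S,4R)-4-[(tert-butyldimethylsilyl)oxy]-6-methoxy-2-[(2R)-2-oxidopentadecyl]cyclohexa-2,5-dien-1-olate F11. Acetic anhydride is added to the cold solution and acylates both alkoxides to give 15 directly.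

**Further compounds**
F1 | step 7 | (4R)-heptadec-1-yn-4-yl acetate | CCCCCCCCCCCCC[C@H](CC#C)OC(C)=O
F2 | step 7 | 4-hydroxybut-2-yn-1-yl acetate | CC(=O)OCC#CCO
F3 | step 7 | 4-oxobut-2-yn-1-yl acetate | CC(=O)OCC#CC=O
F4 | step 7 | (2E)-3-methoxy-4-oxobut-2-en-1-yl acetate | CC(=O)OC/C(OC)=C\C=O
F5 | step 7 | (1Z,3E)-4-[(tert-butyldimethylsilyl)oxy]-2-methoxybuta-1,3-dien-1-yl acetate | CC(=O)O/C=C(OC)/C=C/O[Si](C)(C)C(C)(C)C
F6 | step 7 | (1R,4S)-2-[(2R)-2-(acetyloxy)pentadecyl]-4-[(tert-butyldimethylsilyl)oxy]-6-methoxycyclohexa-2,5-dien-1-yl acetate | CCCCCCCCCCCCC[C@H](CC1=C[C@H](O[Si](C)(C)C(C)(C)C)C=C(OC)[C@@H]1OC(C)=O)OC(C)=O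
F7 | step 6 | methyl (2Z)-4-[(tert-butyldimethylsilyl)oxy]-2-methoxybut-2-enoate | COC(=O)/C(OC)=C/CO[Si](C)(C)C(C)(C)C
F8 | step 6 | (2Z)-4-[(tert-butyldimethylsilyl)oxy]-2-methoxybut-2-en-1-ol | OC/C(OC)=C/CO[Si](C)(C)C(C)(C)C
F9 | step 6 | (2Z)-4-[(tert-butyldimethylsilyl)oxy]-2-methoxybut-2-enal | O=C/C(OC)=C/CO[Si](C)(C)C(C)(C)C
F10 | step 6 | {[(4R)-heptadec-1-yn-4-yl]oxy}di(propan-2-yl)silyl trifluoromethanesulfonate | CCCCCCCCCCCCC[C@H](CC#C)O[Si](C(C)C)(C(C)C)OS(=O)(=O)C(F)(F)F
F11 | step 8 | dilithium (1S,4R)-4-[(tert-butyldimethylsilyl)oxy]-6-methoxy-2-[(2R)-2-oxidopentadecyl]cyclohexa-2,5-dien-1-olate | CCCCCCCCCCCCC[C@H](CC1=C[C@@H](O[Si](C)(C)C(C)(C)C)C=C(OC)[C@H]1O[Li])O[Li]
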